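**Strategy.** The seven-membered ring is grown last from a six-membered ketone. In the target, C8 carries the vinylic methyl and sits between the alkene carbon C7 and the oxygenated C9, so C8 and its methyl can be delivered together as a chloro(methyl)carbenoid: cyclopropanation of the C7=C9 silyl enol ether of a trans-hydrindanone and opening of the chlorocyclopropane make C7–C8 and C8–C9, break C7–C9 and leave the 8-methyl-7-en-9-one in one operation. The precursor is a trans-fused hydrindane silyl enol ether that already carries C1 (angular methyl), C4 (silylated isopropyl carbinol), C5 and C6 (silyl ether), built by conjugate addition, Grignard addition and a six-membered aldol closure.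

Key step: step 9

Remark: daucane numbering is used for the atoms (C1 quaternary ring-fusion carbon with the methyl, C4 isopropyl carbinol, C5 ring-fusion CH, C6–C10 the remaining ring carbons); β is the face of the C1 methyl, α the face of H5.

Assumption: the enantiomer of the phosphoramidite ligand in step 2 that gives (R)-C1 can be identified by trial.

**Route**

Step 1
Reactants: 1 3-ethoxycyclopent-2-en-1-one; 2 allylmagnesium bromide
Product: 4 3-allylcyclopent-2-en-1-one, via bromomagnesium alkoxide adduct 3 (not isolated)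
Conditions: THF, 0 °C; then 1 M HCl, 0 °C
Reagents that add atoms: water, O
Why: 1,2-addition of the Grignard reagent to the vinylogous ester carbonyl, then acid hydrolysis with allylic transposition (Stork–Danheiser sequence), should give the 3-substituted enone, and no stereocentre is formed.

Step 2
Reactants: 4 3-allylcyclopent-2-en-1-one
Product: 6 (R)-[(3-allyl-3-methylcyclopent-1-en-1-yl)oxy]trimethylsilane, via dimethylaluminium enolate 5 (not isolated)
Conditions: AlMe3, Cu(OTf)2 (2 mol %), BINOL-derived phosphoramidite of bis(1-phenylethyl)amine (4 mol %; axis and both centres of like configuration, in the enantiomeric series that gives the (R) product), Et2O, −30 °C; then TMSOTf, THF, −30 → 0 °C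
Reagents that add atoms: trimethylaluminium, C[Al](C)C; trimethylsilyl trifluoromethanesulfonate, C[Si](C)(C)OS(=O)(=O)C(F)(F)F
Why: copper-catalysed asymmetric conjugate addition of the methylaluminium reagent to the β-substituted enone builds the quaternary C1 centre with the face set by the chiral ligand, and O-silylation of the aluminium enolate stores the enolate regiospecifically on the C4–C5 side.

Step 3
Reactants: 6 (R)-[(3-allyl-3-methylcyclopent-1-en-1-yl)oxy]trimethylsilane
Product: 7 (2S,3R)-3-allyl-2-(dimethoxymethyl)-3-methylcyclopentan-1-one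
Conditions: HC(OMe)3, BF3·OEt2, CH2Cl2, −78 °C; then K2CO3, MeOH, 25 °C
Reagents that add atoms: trimethyl orthoformate, COC(OC)OC
Why: Mukaiyama-type addition of the silyl enol ether to the dimethoxycarbenium ion installs C6 at the acetal oxidation level, and because the new C5 centre is epimerisable, equilibration in basic methanol should enrich the epimer with the acetal trans to the allyl arm and cis to the smaller methyl, the two epimers being separated and the unwanted one re-equilibrated.

Step 4
Reactants: 7 (2S,3R)-3-allyl-2-(dimethoxymethyl)-3-methylcyclopentan-1-one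
Product: 8 (1R,2R,3R)-3-allyl-2-(dimethoxymethyl)-3-methyl-1-(propan-2-yl)cyclopentan-1-ol
Conditions: i-PrMgCl, LaCl3·2LiCl, THF, 0 °C
Reagents that add atoms: isopropylmagnesium chloride, CC(C)[Mg]Cl
Why: lanthanum-assisted Grignard 1,2-addition suppresses enolisation and reduction of the hindered cyclopentanone, and the isopropyl group should enter the carbonyl face opposite the neighbouring C5 acetal substituent, which places the C4 hydroxyl cis to C6 and to the angular methyl.

Step 5
Reactants: 8 (1R,2R,3R)-3-allyl-2-(dimethoxymethyl)-3-methyl-1-(propan-2-yl)cyclopentan-1-ol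
Product: 9 (1R,2R,5R)-2-allyl-2-methyl-5-(propan-2-yl)-5-[(triethylsilyl)oxy]cyclopentane-1-carbaldehyde
Conditions: TESOTf, 2,6-lutidine, CH2Cl2, 0 °C; then H2O
Reagents that add atoms: triethylsilyl trifluoromethanesulfonate, CC[Si](CC)(CC)OS(=O)(=O)C(F)(F)F; water, O
Why: O-silylation of the tertiary alcohol and silyl-triflate-mediated cleavage of the dimethyl acetal through a pyridinium-type intermediate release the aldehyde under non-acidic conditions, so that no free β-hydroxy aldehyde prone to dehydration or retro-aldol cleavage is present and no stereocentre changes.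

Step 6
Reactants: 9 (1R,2R,5R)-2-allyl-2-methyl-5-(propan-2-yl)-5-[(triethylsilyl)oxy]cyclopentane-1-carbaldehyde
Product: 10 (1R,2R,5R)-2-methyl-2-(2-oxopropyl)-5-(propan-2-yl)-5-[(triethylsilyl)oxy]cyclopentane-1-carbaldehyde
Conditions: PdCl2 (10 mol %), CuCl, O2 (1 atm), DMF/H2O, 25 °C
Reagents that add atoms: water, O; dioxygen, O=O
Why: Tsuji–Wacker oxidation converts the terminal alkene into the methyl ketone with Markovnikov regiochemistry, while the hindered aldehyde and the tertiary silyl ether should be untouched.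

Step 7
Reactants: 10 (1R,2R,5R)-2-methyl-2-(2-oxopropyl)-5-(propan-2-yl)-5-[(triethylsilyl)oxy]cyclopentane-1-carbaldehyde
Product: 12 (1R,3aR,7S,7aS)-3a-methyl-1-(propan-2-yl)-1-[(triethylsilyl)oxy]-7-[(trimethylsilyl)oxy]octahydro-5H-inden-5-one, via lithium aldolate 11 (not isolated)
Conditions: LiN(SiMe3)2, THF, −78 → −20 °C; then TMSCl, −78 → 0 °C
Reagents that add atoms: chlorotrimethylsilane, C[Si](C)(C)Cl
Why: the bulky amide deprotonates only the unhindered methyl of the ketone and the enolate closes onto the aldehyde in a 6-(enolendo)-exo-trig intramolecular aldol addition through a chair with the aldehyde oxygen equatorial, away from the axial angular methyl, so that C6 receives its oxygen α on a trans-fused hydrindanone whose fusion was preset at C1 and C5, and the reversible aldolate is then silylated on oxygen.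

Step 8
Reactants: 12 (1R,3aR,7S,7aS)-3a-methyl-1-(propan-2-yl)-1-[(triethylsilyl)oxy]-7-[(trimethylsilyl)oxy]octahydro-5H-inden-5-one
Product: 13 (1R,3aR,7S,7aS)-3a-methyl-1-(propan-2-yl)-1-[(triethylsilyl)oxy]-5,7-bis[(trimethylsilyl)oxy]-2,3,3a,4,7,7a-hexahydro-1H-indene
Conditions: lithium diisopropylamide, TMSCl, THF, −78 °C; then Et3N
Reagents that add atoms: chlorotrimethylsilane, C[Si](C)(C)Cl
Why: kinetic enol silylation with internal quench should take place at C7 and not at the neopentyl C10 next to quaternary C1 (the preference that 2-oxo steroids show for enolisation away from the angular centre), and immediate O-silylation at low temperature forestalls β-elimination of the equatorial C6 silyloxy group, with no stereocentre changed.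

Step 9
Reactants: 13 (1R,3aR,7S,7aS)-3a-methyl-1-(propan-2-yl)-1-[(triethylsilyl)oxy]-5,7-bis[(trimethylsilyl)oxy]-2,3,3a,4,7,7a-hexahydro-1H-indene; 14 1,1-dichloroethane
Product: 17 (1R,3aR,8S,8aS)-8-hydroxy-3a,6-dimethyl-1-(propan-2-yl)-1-[(triethylsilyl)oxy]-2,3,3a,4,8,8a-hexahydroazulen-5(1H)-one, via chloro(methyl)cyclopropane adduct 15 (not isolated), via bis-silyl enone 16 (not isolated)
Conditions: n-BuLi (slow addition), Et2O, −40 °C; then Et3N, toluene, 110 °C; then citric acid, MeOH, 25 °C
Reagents that add atoms: none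
Why: Deprotonation of 1,1-dichloroethane gives 1,1-dichloroethyllithium, which transfers chloro(methyl)carbene to the electron-rich C7=C9 enol ether, the only alkene present, in a [2+1] addition that forms C7–C8 and C8–C9. On heating, the adduct with chlorine on the side of the six-membered ring ionises with concerted disrotatory two-electron electrocyclic opening of the shared C7–C9 bond, assisted by the siloxy oxygen, and the 2-siloxyallyl cation loses Me3SiCl to give the seven-membered 8-methyl-7-en-9-one. The closest known reaction type is the addition of chloro(methyl)carbene to silyl enol ethers of cycloalkanones followed by thermal ring enlargement to 2-methylcycloalk-2-enones. The three-membered ring closes by cheletropic carbene addition and the seven-membered ring arises by ring enlargement of the six-membered ring, not by end-to-end cyclisation. No lasting stereocentre is created, since the cyclopropane centres vanish on opening and C1, C4, C5 and C6 are spectators. The step needs regioselectivity, which the position of the enol ether double bond in 13 secures, and an endo chlorine, which the usual preference of chlorocarbenoids to place chlorine syn to the ring should provide; the mild acidic methanolysis then frees only the secondary C6 trimethylsilyl ether.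

Step 10
Reactants: 18 4-hydroxybenzoic acid
Product: 20 4-[(tert-butyldimethylsilyl)oxy]benzoic acid, via bis-silylated acid 19 (not isolated)
Conditions: TBSCl, imidazole, DMF, 25 °C; then AcOH, THF/H2O, 25 °C
Reagents that add atoms: tert-butyldimethylsilyl chloride, CC(C)(C)[Si](C)(C)Cl
Why: O-silylation of phenol and acid followed by selective hydrolysis of the labile silyl ester leaves the phenol masked as its silyl ether, and no stereocentre is involved.

Step 11
Reactants: 17 (1R,3aR,8S,8aS)-8-hydroxy-3a,6-dimethyl-1-(propan-2-yl)-1-[(triethylsilyl)oxy]-2,3,3a,4,8,8a-hexahydroazulen-5(1H)-one; 20 4-[(tert-butyldimethylsilyl)oxy]benzoic acid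
Product: 21 (3R,3aS,4S,8aR)-6,8a-dimethyl-7-oxo-3-(propan-2-yl)-3-[(triethylsilyl)oxy]-1,2,3,3a,4,7,8,8a-octahydroazulen-4-yl 4-[(tert-butyldimethylsilyl)oxy]benzoate
Conditions: EDC·HCl, DMAP, CH2Cl2, 25 °C
Reagents that add atoms: none
Why: carbodiimide-mediated Steglich esterification acylates the only free hydroxyl (secondary, allylic, at C6) with retention at C6, the tertiary C4 alcohol being silylated.

Step 12
Reactants: 21 (3R,3aS,4S,8aR)-6,8a-dimethyl-7-oxo-3-(propan-2-yl)-3-[(triethylsilyl)oxy]-1,2,3,3a,4,7,8,8a-octahydroazulen-4-yl 4-[(tert-butyldimethylsilyl)oxy]benzoate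
Product: 22 (3R,3aS,4S,7R,8aR)-7-hydroxy-6,8a-dimethyl-3-(propan-2-yl)-3-[(triethylsilyl)oxy]-1,2,3,3a,4,7,8,8a-octahydroazulen-4-yl 4-[(tert-butyldimethylsilyl)oxy]benzoate
Conditions: NaBH4, CeCl3·7H2O, MeOH, −78 → −40 °C
Reagents that add atoms: none
Why: Luche reduction delivers hydride 1,2 to the enone carbonyl, and attack from the α-face, opposite the axial angular methyl that shields the β-face of C9 across C10, should give the 9β (pseudoaxial) allylic alcohol.

Step 13
Reactants: 22 (3R,3aS,4S,7R,8aR)-7-hydroxy-6,8a-dimethyl-3-(propan-2-yl)-3-[(triethylsilyl)oxy]-1,2,3,3a,4,7,8,8a-octahydroazulen-4-yl 4-[(tert-butyldimethylsilyl)oxy]benzoate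
Product: 23 (3R,3aS,4S,7S,8aR)-7-acetoxy-6,8a-dimethyl-3-(propan-2-yl)-3-[(triethylsilyl)oxy]-1,2,3,3a,4,7,8,8a-octahydroazulen-4-yl 4-[(tert-butyldimethylsilyl)oxy]benzoate
Conditions: AcOH, PPh3, DIAD, toluene, 0 → 25 °C
Reagents that add atoms: acetic acid, CC(=O)O
Why: Mitsunobu esterification displaces the activated allylic oxygen by SN2 with inversion, acetate entering from the less hindered α-face, which sets the 9α-acetoxy configuration of the target.

Step 14
Reactants: 23 (3R,3aS,4S,7S,8aR)-7-acetoxy-6,8a-dimethyl-3-(propan-2-yl)-3-[(triethylsilyl)oxy]-1,2,3,3a,4,7,8,8a-octahydroazulen-4-yl 4-[(tert-butyldimethylsilyl)oxy]benzoate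
Product: 24 (3R,3aS,4S,7S,8aR)-7-acetoxy-3-hydroxy-6,8a-dimethyl-3-(propan-2-yl)-1,2,3,3a,4,7,8,8a-octahydroazulen-4-yl 4-hydroxybenzoate
Conditions: HF·pyridine, pyridine, THF, 0 → 25 °C
Reagents that add atoms: none
Why: fluoride-mediated desilylation removes the phenolic and the tertiary silyl ether without touching the two esters, and no stereocentre is affected.

**Compound list**

1 | 3-ethoxycyclopent-2-en-1-one | CCOC1=CC(=O)CC1 | starting material
2 | allylmagnesium bromide | C=CC[Mg]Br | starting material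
3 | bromomagnesium 1-allyl-3-ethoxycyclopent-2-en-1-olate (racemic; the carbinol centre is lost on hydrolysis) | C=CCC1(O[Mg]Br)C=C(OCC)CC1 | intermediate
4 | 3-allylcyclopent-2-en-1-one | C=CCC1=CC(=O)CC1 | intermediate
5 | dimethylaluminium (R)-3-allyl-3-methylcyclopent-1-en-1-olate | C=CC[C@@]1(C)CCC(O[Al](C)C)=C1 | intermediate
6 | (R)-[(3-allyl-3-methylcyclopent-1-en-1-yl)oxy]trimethylsilane | C=CC[C@@]1(C)CCC(O[Si](C)(C)C)=C1 | intermediate
7 | (2S,3R)-3-allyl-2-(dimethoxymethyl)-3-methylcyclopentan-1-one (acetal trans to allyl) | C=CC[C@@]1(C)CCC(=O)[C@@H]1C(OC)OC | intermediate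
8 | (1R,2R,3R)-3-allyl-2-(dimethoxymethyl)-3-methyl-1-(propan-2-yl)cyclopentan-1-ol | C=CC[C@@]1(C)CC[C@@](O)(C(C)C)[C@@H]1C(OC)OC | intermediate
9 | (1R,2R,5R)-2-allyl-2-methyl-5-(propan-2-yl)-5-[(triethylsilyl)oxy]cyclopentane-1-carbaldehyde | C=CC[C@@]1(C)CC[C@@](O[Si](CC)(CC)CC)(C(C)C)[C@@H]1C=O | intermediate
10 | (1R,2R,5R)-2-methyl-2-(2-oxopropyl)-5-(propan-2-yl)-5-[(triethylsilyl)oxy]cyclopentane-1-carbaldehyde | CC(=O)C[C@@]1(C)CC[C@@](O[Si](CC)(CC)CC)(C(C)C)[C@@H]1C=O | intermediate
11 | lithium (1R,3aR,7S,7aS)-3a-methyl-5-oxo-1-(propan-2-yl)-1-[(triethylsilyl)oxy]octahydro-1H-inden-7-olate (trans-fused aldolate) | O=C1C[C@@]2(C)CC[C@@](O[Si](CC)(CC)CC)(C(C)C)[C@@H]2[C@@H](O[Li])C1 | intermediate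
12 | (1R,3aR,7S,7aS)-3a-methyl-1-(propan-2-yl)-1-[(triethylsilyl)oxy]-7-[(trimethylsilyl)oxy]octahydro-5H-inden-5-one (trans-fused; C6 oxygen α, equatorial) | O=C1C[C@@]2(C)CC[C@@](O[Si](CC)(CC)CC)(C(C)C)[C@@H]2[C@@H](O[Si](C)(C)C)C1 | intermediate
13 | (1R,3aR,7S,7aS)-3a-methyl-1-(propan-2-yl)-1-[(triethylsilyl)oxy]-5,7-bis[(trimethylsilyl)oxy]-2,3,3a,4,7,7a-hexahydro-1H-indene (C7=C9 enol ether; key-step precursor) | C1=C(O[Si](C)(C)C)C[C@@]2(C)CC[C@@](O[Si](CC)(CC)CC)(C(C)C)[C@@H]2[C@H]1O[Si](C)(C)C | intermediate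
14 | 1,1-dichloroethane | CC(Cl)Cl | starting material
15 | chloro(methyl)cyclopropane adduct of 13 (C8 with Cl and CH3 bridges C7 and C9; mixture at the three transient cyclopropane centres) | C[Si](C)(C)OC12C[C@@]3(C)CC[C@@](O[Si](CC)(CC)CC)(C(C)C)[C@@H]3[C@@H](O[Si](C)(C)C)C1C2(C)Cl | intermediate
16 | (1R,3aR,8S,8aS)-3a,6-dimethyl-1-(propan-2-yl)-1-[(triethylsilyl)oxy]-8-[(trimethylsilyl)oxy]-2,3,3a,4,8,8a-hexahydroazulen-5(1H)-one (4,6-bis(silyloxy)dauc-7-en-9-one) | O=C1C[C@@]2(C)CC[C@@](O[Si](CC)(CC)CC)(C(C)C)[C@@H]2[C@@H](O[Si](C)(C)C)C=C1C | intermediate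
17 | (1R,3aR,8S,8aS)-8-hydroxy-3a,6-dimethyl-1-(propan-2-yl)-1-[(triethylsilyl)oxy]-2,3,3a,4,8,8a-hexahydroazulen-5(1H)-one | O=C1C[C@@]2(C)CC[C@@](O[Si](CC)(CC)CC)(C(C)C)[C@@H]2[C@@H](O)C=C1C | intermediate
18 | 4-hydroxybenzoic acid | O=C(O)c1ccc(O)cc1 | starting material
19 | tert-butyldimethylsilyl 4-[(tert-butyldimethylsilyl)oxy]benzoate | CC(C)(C)[Si](C)(C)Oc1ccc(cc1)C(=O)O[Si](C)(C)C(C)(C)C | intermediate
20 | 4-[(tert-butyldimethylsilyl)oxy]benzoic acid | CC(C)(C)[Si](C)(C)Oc1ccc(cc1)C(=O)O | intermediate
21 | (3R,3aS,4S,8aR)-6,8a-dimethyl-7-oxo-3-(propan-2-yl)-3-[(triethylsilyl)oxy]-1,2,3,3a,4,7,8,8a-octahydroazulen-4-yl 4-[(tert-butyldimethylsilyl)oxy]benzoate | O=C1C[C@@]2(C)CC[C@@](O[Si](CC)(CC)CC)(C(C)C)[C@@H]2[C@@H](OC(=O)c2ccc(O[Si](C)(C)C(C)(C)C)cc2)C=C1C | intermediate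
22 | (3R,3aS,4S,7R,8aR)-7-hydroxy-6,8a-dimethyl-3-(propan-2-yl)-3-[(triethylsilyl)oxy]-1,2,3,3a,4,7,8,8a-octahydroazulen-4-yl 4-[(tert-butyldimethylsilyl)oxy]benzoate (9β-alcohol) | O[C@@H]1C[C@@]2(C)CC[C@@](O[Si](CC)(CC)CC)(C(C)C)[C@@H]2[C@@H](OC(=O)c2ccc(O[Si](C)(C)C(C)(C)C)cc2)C=C1C | intermediate
23 | (3R,3aS,4S,7S,8aR)-7-acetoxy-6,8a-dimethyl-3-(propan-2-yl)-3-[(triethylsilyl)oxy]-1,2,3,3a,4,7,8,8a-octahydroazulen-4-yl 4-[(tert-butyldimethylsilyl)oxy]benzoate (9α-acetate) | CC(=O)O[C@H]1C[C@@]2(C)CC[C@@](O[Si](CC)(CC)CC)(C(C)C)[C@@H]2[C@@H](OC(=O)c2ccc(O[Si](C)(C)C(C)(C)C)cc2)C=C1C | intermediate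
24 | (3R,3aS,4S,7S,8aR)-7-acetoxy-3-hydroxy-6,8a-dimethyl-3-(propan-2-yl)-1,2,3,3a,4,7,8,8a-octahydroazulen-4-yl 4-hydroxybenzoate | CC(=O)O[C@H]1C[C@@]2(C)CC[C@@](O)(C(C)C)[C@@H]2[C@@H](OC(=O)c2ccc(O)cc2)C=C1C | target

**Step count and risks**

Total step count: 14. Longest linear sequence: 13 steps (steps 1–9 and 11–14); step 10 is a one-step side branch.

The three steps most likely to fail:

Step 9. The carbenoid may decompose before it reaches the hindered enol ether, the alkyllithium may cleave the enol silyl ether, or the adduct may form mainly with chlorine exo, which cannot open in the disrotatory sense. The fallback inserts a CH2 carbon first and adds the methyl afterwards. It sets out from 13: zinc-carbenoid cyclopropanation (Et2Zn, CH2I2, Simmons–Smith type) gives the siloxycyclopropane F1. Oxidative cleavage of the internal cyclopropane bond with FeCl3 in DMF gives the ring-enlarged 7-chloro ketone F2, and NaOAc in MeOH eliminates HCl to the enone without the C8 methyl F3. α-Iodination (I2, pyridine) gives the 8-iodo enone F4, and Suzuki–Miyaura methylation (trimethylboroxine, Pd(PPh3)4, K2CO3) comes back to the route at 16, which is taken through the acidic methanolysis of step 9 to 17.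

Step 3. The methyl and allyl groups on C1 differ little in size, so facial selectivity in the C–C bond formation and the epimer ratio at C5 after equilibration may both be poor, and the wrong epimer would pass its configuration on to C4 in step 4. The fallback replaces substrate control by catalyst control. It sets out from 6: hydroxymethylation with aqueous formaldehyde under Sc(OTf)3 and a chiral 2,2'-bipyridine diol ligand gives the hydroxymethyl ketone F5, with C5 fixed by the catalyst. Excess i-PrMgCl with LaCl3·2LiCl adds opposite the CH2O arm to give the diol F6. TEMPO with PhI(OAc)2 oxidises only the primary alcohol to the hydroxy aldehyde F7, and TESOTf with 2,6-lutidine silylates the tertiary alcohol, which comes back to the route at 9.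

Step 8. Enolisation may occur toward C10, which would send C8 into the C9–C10 bond, or the C6 silyloxy group may be lost by β-elimination from the enolate. The fallback generates the enolate regiospecifically. It sets out from 10: aldol condensation (piperidinium acetate, toluene, 80 °C) gives the C6=C7 enone F8. Nucleophilic epoxidation (H2O2, NaOH, MeOH) from the face opposite the angular methyl gives the 6α,7α-epoxy ketone F9. Two-electron reductive opening with lithium naphthalenide in THF at −78 °C produces only the C7=C9 enolate together with the C6 alkoxide, and trapping both with TMSCl comes back to the route at 13.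

Further compounds
F1 | step 9 | siloxycyclopropane (CH2 bridging C7 and C9 of 13) | C[Si](C)(C)OC12C[C@@]3(C)CC[C@@](O[Si](CC)(CC)CC)(C(C)C)[C@@H]3[C@@H](O[Si](C)(C)C)C1C2
F2 | step 9 | ring-enlarged 7-chloro ketone (no methyl on C8; mixture at C7) | O=C1C[C@@]2(C)CC[C@@](O[Si](CC)(CC)CC)(C(C)C)[C@@H]2[C@@H](O[Si](C)(C)C)C(Cl)C1
F3 | step 9 | 4-(triethylsilyloxy)-6-(trimethylsilyloxy) cyclohept-7-en-9-one without the C8 methyl | O=C1C[C@@]2(C)CC[C@@](O[Si](CC)(CC)CC)(C(C)C)[C@@H]2[C@@H](O[Si](C)(C)C)C=C1
F4 | step 9 | 8-iodo enone | O=C1C[C@@]2(C)CC[C@@](O[Si](CC)(CC)CC)(C(C)C)[C@@H]2[C@@H](O[Si](C)(C)C)C=C1I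
F5 | step 3 | (2S,3R)-3-allyl-2-(hydroxymethyl)-3-methylcyclopentan-1-one | C=CC[C@@]1(C)CCC(=O)[C@@H]1CO
F6 | step 3 | (1R,2S,3R)-3-allyl-2-(hydroxymethyl)-3-methyl-1-(propan-2-yl)cyclopentan-1-ol | C=CC[C@@]1(C)CC[C@@](O)(C(C)C)[C@@H]1CO
F7 | step 3 | (1R,2R,5R)-2-allyl-5-hydroxy-2-methyl-5-(propan-2-yl)cyclopentane-1-carbaldehyde | C=CC[C@@]1(C)CC[C@@](O)(C(C)C)[C@@H]1C=O
F8 | step 8 | (1R,3aR,7aR)-3a-methyl-1-(propan-2-yl)-1-[(triethylsilyl)oxy]-1,2,3,3a,4,7a-hexahydro-5H-inden-5-one (C6=C7 enone) | O=C1C[C@@]2(C)CC[C@@](O[Si](CC)(CC)CC)(C(C)C)[C@@H]2C=C1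
F9 | step 8 | 6α,7α-epoxy ketone of F8 | O=C1C[C@@]2(C)CC[C@@](O[Si](CC)(CC)CC)(C(C)C)[C@@H]2[C@H]2O[C@@H]12
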